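**Strategy**

Eudesmane numbering is used (ring A: C1–C5, C10; ring B: C5–C10; C14 on C10, C15 on C4, C1' benzylic). Ring A is closed last at C3–C4. Because C4 is allylic to the ring B C5=C6 bond and bears C15, it is carried as the brominated inner carbon of a C15=C4–C5=C6 diene, and C3 as the end of a vinyl group on C1. One-pot hydroboration and intramolecular B-alkyl Suzuki–Miyaura coupling closes ring A with an exocyclic C4=C15 bond, later reduced from the face opposite C14. The precursor is a carvone-derived ring B bromodiene whose quaternary C10 carries the C1(vinyl)–C1'(isobutyl)(aryl) chain.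

Key step: step 11

Remark: (S)-(+)-carvone and 5,7-dimethoxycoumarin are taken as commercial starting materials; in step 7 the ligand enantiomer is taken to be the one that gives the 4S lactone.

**Route**

Step 1
Reactants: 1 (S)-(+)-carvone
Product: 3 (5R,6R)-6-[(tert-butyldimethylsilyl)oxy]-2-methyl-5-(prop-1-en-2-yl)cyclohex-2-en-1-one, via silyl dienol ether 2 (not isolated)
Conditions: LiN(i-Pr)2, THF, −78 °C; t-BuMe2SiCl, DMPU, −78 to 0 °C; then mCPBA, NaHCO3, hexane/CH2Cl2, −20 to 0 °C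
Reagents that add atoms: tert-butyldimethylsilyl chloride CC(C)(C)[Si](C)(C)Cl; 3-chloroperbenzoic acid OOC(=O)c1cccc(Cl)c1
Why: Kinetic deprotonation at the α'-carbon (C6) and O-silylation give the cross-conjugated 2-silyloxydiene, whose enol ether double bond is the most electron-rich alkene and should be epoxidised anti to the adjacent isopropenyl group; a 1,4-silyl shift then gives the α-silyloxy ketone with the C6 oxygen trans to the C7 substituent (Rubottom oxidation).

Step 2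
Reactants: 3 (5R,6R)-6-[(tert-butyldimethylsilyl)oxy]-2-methyl-5-(prop-1-en-2-yl)cyclohex-2-en-1-one
Product: 5 (5R,6R)-6-[(tert-butyldimethylsilyl)oxy]-2-methyl-5-(prop-1-en-2-yl)cyclohex-1-en-1-yl trifluoromethanesulfonate, via lithium enolate 4 (not isolated)
Conditions: LiBH(s-Bu)3, THF, −78 °C; then PhNTf2, −78 to 0 °C
Reagents that add atoms: N-phenylbis(trifluoromethanesulfonimide) O=S(=O)(N(c1ccccc1)S(=O)(=O)C(F)(F)F)C(F)(F)F
Why: Conjugate hydride addition to the enone generates the tetrasubstituted enolate regiospecifically and PhNTf2 traps it on oxygen (conjugate reduction–enolate triflation), which fixes the C5=C10 double bond and a coupling handle at C5 without touching C6 or C7.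

Step 3
Reactants: 5 (5R,6R)-6-[(tert-butyldimethylsilyl)oxy]-2-methyl-5-(prop-1-en-2-yl)cyclohex-1-en-1-yl trifluoromethanesulfonate
Product: 7 tert-butyl{[(1R,6R)-2-ethynyl-3-methyl-6-(prop-1-en-2-yl)cyclohex-2-en-1-yl]oxy}dimethylsilane, via silylalkyne 6 (not isolated)
Conditions: Me3SiC≡CH, Pd(PPh3)2Cl2 (5 mol%), CuI (10 mol%), Et3N, DMF, 40 °C; then K2CO3 (cat.), MeOH, rt
Reagents that add atoms: ethynyltrimethylsilane C#C[Si](C)(C)C
Why: Sonogashira coupling of the vinyl triflate installs C4 and C15 as an alkyne, and the C-silyl group is removed by base-catalysed methanolysis in the same flask.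

Step 4
Reactants: 7 tert-butyl{[(1R,6R)-2-ethynyl-3-methyl-6-(prop-1-en-2-yl)cyclohex-2-en-1-yl]oxy}dimethylsilane
Product: 9 {[(1R,6R)-2-(1-bromoethenyl)-3-methyl-6-(prop-1-en-2-yl)cyclohex-2-en-1-yl]oxy}(tert-butyl)dimethylsilane, via alkenylborane 8 (not isolated)
Conditions: B-bromo-9-BBN, CH2Cl2, −78 to 0 °C; then AcOH, rt
Reagents that add atoms: B-bromo-9-borabicyclo[3.3.1]nonane BrB1C2CCCC1CCC2
Why: syn-Bromoboration of the terminal alkyne places bromine on the internal carbon C4 and boron on C15, and protonolysis of the alkenyl–boron bond with acetic acid gives the 2-bromo-1,3-diene; the alkenes and the silyl ether should be inert at low temperature.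

Step 5
Reactants: 9 {[(1R,6R)-2-(1-bromoethenyl)-3-methyl-6-(prop-1-en-2-yl)cyclohex-2-en-1-yl]oxy}(tert-butyl)dimethylsilane
Product: 11 2-{(1S,2R)-3-(1-bromoethenyl)-2-[(tert-butyldimethylsilyl)oxy]-4-methylcyclohex-3-en-1-yl}propan-2-ol, via organomercurial 10 (not isolated)
Conditions: Hg(OAc)2, THF/H2O, rt; then NaOH, NaBH4, 0 °C
Reagents that add atoms: water O
Why: Markovnikov oxymercuration–demercuration hydrates the electron-rich 1,1-disubstituted isopropenyl group to the C11 tertiary alcohol, the bromine-deactivated diene and the hindered tetrasubstituted alkene reacting more slowly.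

Step 6
Reactants: 11 2-{(1S,2R)-3-(1-bromoethenyl)-2-[(tert-butyldimethylsilyl)oxy]-4-methylcyclohex-3-en-1-yl}propan-2-ol
Product: 12 (1R,6S)-2-(1-bromoethenyl)-6-(2-hydroxypropan-2-yl)-3-methylcyclohex-2-en-1-ol
Conditions: HF·pyridine, pyridine, THF, 0 °C to rt
Reagents that add atoms: none
Why: Fluoride-mediated cleavage of the silyl ether (Si–O to Si–F exchange) frees the allylic C6 hydroxyl without affecting the vinyl bromide or the tertiary alcohol.

Step 7
Reactants: 13 5,7-dimethoxycoumarin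
Product: 14 (4S)-5,7-dimethoxy-4-(2-methylpropyl)-3,4-dihydro-2H-chromen-2-one
Conditions: i-BuMgBr, CuBr·SMe2 (5 mol%), Josiphos-type ferrocenyl diphosphine (6 mol%), t-BuOMe, −78 °C; aq. NH4Cl
Reagents that add atoms: isobutylmagnesium bromide CC(C)C[Mg]Br
Why: Copper-catalysed asymmetric conjugate addition of the Grignard reagent to the unsaturated lactone, in which the chiral diphosphine on copper selects the face of C4 so that the future C1' is set as S.

Step 8
Reactants: 12 (1R,6S)-2-(1-bromoethenyl)-6-(2-hydroxypropan-2-yl)-3-methylcyclohex-2-en-1-ol; 14 (4S)-5,7-dimethoxy-4-(2-methylpropyl)-3,4-dihydro-2H-chromen-2-one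
Product: 18 (3R,4S)-3-[(1R,4S)-2-(1-bromoethenyl)-4-(2-hydroxypropan-2-yl)-1-methylcyclohex-2-en-1-yl]-5,7-dimethoxy-4-(2-methylpropyl)-3,4-dihydro-2H-chromen-2-one, via potassium phenoxide ester 15 (not isolated), via silyl ketene acetal 16 (not isolated), via hydroxy acid 17 (not isolated)
Conditions: KN(SiMe3)2 (1.05 equiv), THF, −78 °C, then 14, −78 to 0 °C; Me3SiCl then KN(SiMe3)2 (2.5 equiv), −78 °C to 65 °C; 1 M HCl, THF; pyridinium 4-toluenesulfonate (cat.), 4 Å sieves, PhMe, 60 °C; DBU, rt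
Reagents that add atoms: none
Why: The secondary potassium alkoxide of 12 opens the aryl lactone by acyl transfer, the derived silyl ketene acetal undergoes a suprafacial Ireland–Claisen rearrangement that forms C10–C1 on the ring B face that carried the C6 oxygen (trans to the C7 substituent, fixing quaternary C10 with C14 cis to C11), and relactonisation followed by base equilibration of the epimerisable lactone α-carbon should place the bulky C1 substituent trans to the C1' isobutyl group on the chromanone ring, fixing C1.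

Step 9
Reactants: 18 (3R,4S)-3-[(1R,4S)-2-(1-bromoethenyl)-4-(2-hydroxypropan-2-yl)-1-methylcyclohex-2-en-1-yl]-5,7-dimethoxy-4-(2-methylpropyl)-3,4-dihydro-2H-chromen-2-one
Product: 19 (3R,4S)-3-[(1R,4S)-2-(1-bromoethenyl)-4-(2-hydroxypropan-2-yl)-1-methylcyclohex-2-en-1-yl]-5,7-dimethoxy-4-(2-methylpropyl)-3,4-dihydro-2H-chromen-2-ol
Conditions: i-Bu2AlH (2.5 equiv), CH2Cl2, −78 °C; aq. potassium sodium tartrate
Reagents that add atoms: none
Why: Partial reduction of the aryl lactone at low temperature stops at the tetrahedral aluminium hemiacetal, which gives the lactol on work-up; the vinyl bromide is inert to i-Bu2AlH.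

Step 10
Reactants: 19 (3R,4S)-3-[(1R,4S)-2-(1-bromoethenyl)-4-(2-hydroxypropan-2-yl)-1-methylcyclohex-2-en-1-yl]-5,7-dimethoxy-4-(2-methylpropyl)-3,4-dihydro-2H-chromen-2-ol
Product: 21 2-[(1S,4R)-3-(1-bromoethenyl)-4-methyl-4-[(3R,4S)-6-methyl-4-(2,4,6-trimethoxyphenyl)hept-1-en-3-yl]cyclohex-2-en-1-yl]propan-2-ol, via potassium phenoxide 20 (not isolated)
Conditions: Ph3PCH3Br, KN(SiMe3)2, THF, 0 °C to rt; then MeI, DMF, rt
Reagents that add atoms: methyltriphenylphosphonium bromide C[P+](c1ccccc1)(c1ccccc1)c1ccccc1.[Br-]; iodomethane CI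
Why: The lactol opens under the basic ylide to the phenoxide aldehyde, which undergoes Wittig methylenation to give the C2=C3 vinyl group, and the phenoxide is then O-methylated in the same flask (Williamson ether synthesis) while the tertiary alcohol stays un-ionised.

Step 11
Reactants: 21 2-[(1S,4R)-3-(1-bromoethenyl)-4-methyl-4-[(3R,4S)-6-methyl-4-(2,4,6-trimethoxyphenyl)hept-1-en-3-yl]cyclohex-2-en-1-yl]propan-2-ol
Product: 23 2-[(2S,4aR,5R)-4a-methyl-8-methylidene-5-[(1S)-3-methyl-1-(2,4,6-trimethoxyphenyl)butyl]-2,3,4,4a,5,6,7,8-octahydronaphthalen-2-yl]propan-2-ol, via alkylborane 22 (not isolated)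
Conditions: 9-BBN (3 equiv), THF, rt; then Pd(dppf)Cl2 (10 mol%), AsPh3, Cs2CO3, DMF/THF/H2O, 50 °C, high dilution
Reagents that add atoms: none
Why: 9-BBN adds to the monosubstituted C2=C3 vinyl group in the anti-Markovnikov sense and puts boron on C3; zerovalent palladium then inserts into the C4–Br bond of the 2-bromo-1,3-diene, the base-activated primary alkyl group moves from boron to palladium, and reductive elimination from the seven-membered palladacycle joins C3 to C4. The closest known reaction type is the intramolecular B-alkyl Suzuki–Miyaura coupling of an alkyl-9-BBN with a 1-halo-1-alkene, which gives exo-methylene cycloalkanes. Ring A is closed as a six-membered ring in the 6-exo sense with respect to the C4=C15 bond, which stays exocyclic and conjugated to C5=C6. No stereocentre is formed or touched: C1, C1', C7 and C10 are spectators and C4 is set in step 12. The step needs chemoselective hydroboration of the vinyl group over the bromine-bearing diene and the ring alkene, which the steric demand of 9-BBN and the deactivation by bromine should secure, and it needs cyclisation in preference to β-hydride elimination or intermolecular coupling, which the dppf ligand and high dilution should secure.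

Step 12
Reactants: 23 2-[(2S,4aR,5R)-4a-methyl-8-methylidene-5-[(1S)-3-methyl-1-(2,4,6-trimethoxyphenyl)butyl]-2,3,4,4a,5,6,7,8-octahydronaphthalen-2-yl]propan-2-ol
Product: 24 2-[(2S,4aR,5R,8R)-4a,8-dimethyl-5-[(1S)-3-methyl-1-(2,4,6-trimethoxyphenyl)butyl]-2,3,4,4a,5,6,7,8-octahydronaphthalen-2-yl]propan-2-ol
Conditions: 2-nitrobenzenesulfonohydrazide, Et3N, CH2Cl2, rt
Reagents that add atoms: none
Why: Diimide reduction delivers two hydrogens syn and concertedly to the least substituted alkene (the exocyclic C4=C15 bond) and should approach the face of ring A opposite the axial C14 methyl, so that hydrogen enters at C4 anti to C14 and C4 is set as R with C15 cis to C14; the trisubstituted C5=C6 bond should react far more slowly.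

Step 13
Reactants: 24 2-[(2S,4aR,5R,8R)-4a,8-dimethyl-5-[(1S)-3-methyl-1-(2,4,6-trimethoxyphenyl)butyl]-2,3,4,4a,5,6,7,8-octahydronaphthalen-2-yl]propan-2-ol
Product: 25 2-[(2S,4aR,5R,8R)-5-[(1S)-1-(3,5-dibromo-2,4,6-trimethoxyphenyl)-3-methylbutyl]-4a,8-dimethyl-2,3,4,4a,5,6,7,8-octahydronaphthalen-2-yl]propan-2-ol
Conditions: NBS (2.05 equiv), MeCN, −30 to 0 °C
Reagents that add atoms: N-bromosuccinimide O=C1CCC(=O)N1Br
Why: Electrophilic aromatic bromination, in which the two free positions of the trialkoxyarene, each flanked by two methoxy groups, should be far more nucleophilic than the trisubstituted alkene.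

Step 14
Reactants: 25 2-[(2S,4aR,5R,8R)-5-[(1S)-1-(3,5-dibromo-2,4,6-trimethoxyphenyl)-3-methylbutyl]-4a,8-dimethyl-2,3,4,4a,5,6,7,8-octahydronaphthalen-2-yl]propan-2-ol
Product: 27 5-[(1S)-1-[(1R,4R,6S,8aR)-6-(2-hydroxypropan-2-yl)-4,8a-dimethyl-1,2,3,4,6,7,8,8a-octahydronaphthalen-1-yl]-3-methylbutyl]-2,4,6-trimethoxybenzene-1,3-dicarbaldehyde, via trilithio species 26 (not isolated)
Conditions: t-BuLi (5.2 equiv), THF, −78 °C; DMF, −78 to 0 °C; aq. NH4Cl
Reagents that add atoms: N,N-dimethylformamide CN(C)C=O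
Why: After deprotonation of the tertiary alcohol, bromine–lithium exchange at both aryl positions gives a dilithio arene stabilised by the flanking methoxy groups, which is formylated by DMF.

Step 15
Reactants: 27 5-[(1S)-1-[(1R,4R,6S,8aR)-6-(2-hydroxypropan-2-yl)-4,8a-dimethyl-1,2,3,4,6,7,8,8a-octahydronaphthalen-1-yl]-3-methylbutyl]-2,4,6-trimethoxybenzene-1,3-dicarbaldehyde
Product: 28 5-[(1S)-1-[(1R,4R,6S,8aR)-6-(2-hydroxypropan-2-yl)-4,8a-dimethyl-1,2,3,4,6,7,8,8a-octahydronaphthalen-1-yl]-3-methylbutyl]-2,4,6-trihydroxybenzene-1,3-dicarbaldehyde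
Conditions: NaSEt (excess), DMF, 110 °C; then 1 M HCl, 0 °C
Reagents that add atoms: none
Why: Thiolate SN2 O-demethylation of the three aryl methyl ethers, each activated by an ortho formyl group, under non-acidic conditions that should leave the tertiary alcohol and the C5=C6 alkene untouched.

**Compound list**

1 | (S)-(+)-carvone, (5S)-2-methyl-5-(prop-1-en-2-yl)cyclohex-2-en-1-one | CC1=CC[C@@H](CC1=O)C(C)=C | starting material
2 | tert-butyldimethyl{[(3S)-6-methyl-3-(prop-1-en-2-yl)cyclohexa-1,5-dien-1-yl]oxy}silane (silyl dienol ether) | CC1=CC[C@@H](C=C1O[Si](C)(C)C(C)(C)C)C(C)=C | intermediate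
3 | (5R,6R)-6-[(tert-butyldimethylsilyl)oxy]-2-methyl-5-(prop-1-en-2-yl)cyclohex-2-en-1-one | CC1=CC[C@@H]([C@@H](O[Si](C)(C)C(C)(C)C)C1=O)C(C)=C | intermediate
4 | lithium (5R,6R)-6-[(tert-butyldimethylsilyl)oxy]-2-methyl-5-(prop-1-en-2-yl)cyclohex-1-en-1-olate | CC1=C(O[Li])[C@H](O[Si](C)(C)C(C)(C)C)[C@H](CC1)C(C)=C | intermediate
5 | (5R,6R)-6-[(tert-butyldimethylsilyl)oxy]-2-methyl-5-(prop-1-en-2-yl)cyclohex-1-en-1-yl trifluoromethanesulfonate | CC1=C(OS(=O)(=O)C(F)(F)F)[C@H](O[Si](C)(C)C(C)(C)C)[C@H](CC1)C(C)=C | intermediate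
6 | tert-butyldimethyl{[(1R,6R)-3-methyl-6-(prop-1-en-2-yl)-2-[(trimethylsilyl)ethynyl]cyclohex-2-en-1-yl]oxy}silane | CC1=C(C#C[Si](C)(C)C)[C@H](O[Si](C)(C)C(C)(C)C)[C@H](CC1)C(C)=C | intermediate
7 | tert-butyl{[(1R,6R)-2-ethynyl-3-methyl-6-(prop-1-en-2-yl)cyclohex-2-en-1-yl]oxy}dimethylsilane | CC1=C(C#C)[C@H](O[Si](C)(C)C(C)(C)C)[C@H](CC1)C(C)=C | intermediate
8 | 9-[(Z)-2-bromo-2-{(5R,6R)-6-[(tert-butyldimethylsilyl)oxy]-2-methyl-5-(prop-1-en-2-yl)cyclohex-1-en-1-yl}ethenyl]-9-borabicyclo[3.3.1]nonane | CC1=C(/C(Br)=C/B2C3CCCC2CCC3)[C@H](O[Si](C)(C)C(C)(C)C)[C@H](CC1)C(C)=C | intermediate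
9 | {[(1R,6R)-2-(1-bromoethenyl)-3-methyl-6-(prop-1-en-2-yl)cyclohex-2-en-1-yl]oxy}(tert-butyl)dimethylsilane | CC1=C(C(Br)=C)[C@H](O[Si](C)(C)C(C)(C)C)[C@H](CC1)C(C)=C | intermediate
10 | (2-{(1S,2R)-3-(1-bromoethenyl)-2-[(tert-butyldimethylsilyl)oxy]-4-methylcyclohex-3-en-1-yl}-2-hydroxypropyl)mercury acetate, both epimers at the carbinol carbon | CC1=C(C(Br)=C)[C@H](O[Si](C)(C)C(C)(C)C)[C@H](CC1)C(C)(O)C[Hg]OC(C)=O | intermediate
11 | 2-{(1S,2R)-3-(1-bromoethenyl)-2-[(tert-butyldimethylsilyl)oxy]-4-methylcyclohex-3-en-1-yl}propan-2-ol | CC1=C(C(Br)=C)[C@H](O[Si](C)(C)C(C)(C)C)[C@H](CC1)C(C)(C)O | intermediate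
12 | (1R,6S)-2-(1-bromoethenyl)-6-(2-hydroxypropan-2-yl)-3-methylcyclohex-2-en-1-ol (ring hydroxyl trans to the hydroxypropyl group) | CC1=C(C(Br)=C)[C@H](O)[C@H](CC1)C(C)(C)O | intermediate
13 | 5,7-dimethoxycoumarin (5,7-dimethoxy-2H-chromen-2-one) | COc1cc(OC)c2ccc(=O)oc2c1 | starting material
14 | (4S)-5,7-dimethoxy-4-(2-methylpropyl)-3,4-dihydro-2H-chromen-2-one | CC(C)C[C@H]1CC(=O)Oc2cc(OC)cc(OC)c12 | intermediate
15 | potassium phenoxide of (1R,6S)-2-(1-bromoethenyl)-6-(2-hydroxypropan-2-yl)-3-methylcyclohex-2-en-1-yl (3S)-3-(2-hydroxy-4,6-dimethoxyphenyl)-5-methylhexanoate | CC(C)C[C@H](c1c(O[K])cc(OC)cc1OC)CC(=O)O[C@H]1C(C(Br)=C)=C(C)CC[C@@H]1C(C)(C)O | intermediate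
16 | trimethylsilyl ketene acetal of ester 15 with the phenol and the tertiary alcohol as trimethylsilyl ethers | CC(C)C[C@H](c1c(O[Si](C)(C)C)cc(OC)cc1OC)C=C(O[Si](C)(C)C)O[C@H]1C(C(Br)=C)=C(C)CC[C@@H]1C(C)(C)O[Si](C)(C)C | intermediate
17 | (3S)-2-[(1R,4S)-2-(1-bromoethenyl)-4-(2-hydroxypropan-2-yl)-1-methylcyclohex-2-en-1-yl]-3-(2-hydroxy-4,6-dimethoxyphenyl)-5-methylhexanoic acid, both C2 epimers | CC(C)C[C@H](c1c(O)cc(OC)cc1OC)C(C(=O)O)[C@@]2(C)CC[C@H](C(C)(C)O)C=C2C(Br)=C | intermediate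
18 | (3R,4S)-3-[(1R,4S)-2-(1-bromoethenyl)-4-(2-hydroxypropan-2-yl)-1-methylcyclohex-2-en-1-yl]-5,7-dimethoxy-4-(2-methylpropyl)-3,4-dihydro-2H-chromen-2-one (trans lactone) | CC(C)C[C@H]1[C@@H](C(=O)Oc2cc(OC)cc(OC)c12)[C@@]3(C)CC[C@H](C(C)(C)O)C=C3C(Br)=C | intermediate
19 | (3R,4S)-3-[(1R,4S)-2-(1-bromoethenyl)-4-(2-hydroxypropan-2-yl)-1-methylcyclohex-2-en-1-yl]-5,7-dimethoxy-4-(2-methylpropyl)-3,4-dihydro-2H-chromen-2-ol, both anomers | CC(C)C[C@H]1[C@@H](C(O)Oc2cc(OC)cc(OC)c12)[C@@]3(C)CC[C@H](C(C)(C)O)C=C3C(Br)=C | intermediate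
20 | potassium 2-{(3R,4S)-3-[(1R,4S)-2-(1-bromoethenyl)-4-(2-hydroxypropan-2-yl)-1-methylcyclohex-2-en-1-yl]-6-methylhept-1-en-4-yl}-3,5-dimethoxyphenolate | CC(C)C[C@H](c1c(O[K])cc(OC)cc1OC)[C@@H](C=C)[C@@]2(C)CC[C@H](C(C)(C)O)C=C2C(Br)=C | intermediate
21 | 2-[(1S,4R)-3-(1-bromoethenyl)-4-methyl-4-[(3R,4S)-6-methyl-4-(2,4,6-trimethoxyphenyl)hept-1-en-3-yl]cyclohex-2-en-1-yl]propan-2-ol | CC(C)C[C@H](c1c(OC)cc(OC)cc1OC)[C@@H](C=C)[C@@]2(C)CC[C@H](C(C)(C)O)C=C2C(Br)=C | intermediate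
22 | 2-[(1S,4R)-4-[(3R,4S)-1-(9-borabicyclo[3.3.1]nonan-9-yl)-6-methyl-4-(2,4,6-trimethoxyphenyl)heptan-3-yl]-3-(1-bromoethenyl)-4-methylcyclohex-2-en-1-yl]propan-2-ol | CC(C)C[C@H](c1c(OC)cc(OC)cc1OC)[C@@H](CCB3C4CCCC3CCC4)[C@@]2(C)CC[C@H](C(C)(C)O)C=C2C(Br)=C | intermediate
23 | 2-[(2S,4aR,5R)-4a-methyl-8-methylidene-5-[(1S)-3-methyl-1-(2,4,6-trimethoxyphenyl)butyl]-2,3,4,4a,5,6,7,8-octahydronaphthalen-2-yl]propan-2-ol | CC(C)C[C@H](c1c(OC)cc(OC)cc1OC)[C@H]1CCC(=C)C2=C[C@@H](C(C)(C)O)CC[C@@]21C | intermediate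
24 | 2-[(2S,4aR,5R,8R)-4a,8-dimethyl-5-[(1S)-3-methyl-1-(2,4,6-trimethoxyphenyl)butyl]-2,3,4,4a,5,6,7,8-octahydronaphthalen-2-yl]propan-2-ol | CC(C)C[C@H](c1c(OC)cc(OC)cc1OC)[C@H]1CC[C@@H](C)C2=C[C@@H](C(C)(C)O)CC[C@@]21C | intermediate
25 | 2-[(2S,4aR,5R,8R)-5-[(1S)-1-(3,5-dibromo-2,4,6-trimethoxyphenyl)-3-methylbutyl]-4a,8-dimethyl-2,3,4,4a,5,6,7,8-octahydronaphthalen-2-yl]propan-2-ol | CC(C)C[C@H](c1c(OC)c(Br)c(OC)c(Br)c1OC)[C@H]1CC[C@@H](C)C2=C[C@@H](C(C)(C)O)CC[C@@]21C | intermediate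
26 | trilithio species of 25 (3,5-dilithioaryl, lithium tertiary alkoxide) | CC(C)C[C@H](c1c(OC)c([Li])c(OC)c([Li])c1OC)[C@H]1CC[C@@H](C)C2=C[C@@H](C(C)(C)O[Li])CC[C@@]21C | intermediate
27 | 5-[(1S)-1-[(1R,4R,6S,8aR)-6-(2-hydroxypropan-2-yl)-4,8a-dimethyl-1,2,3,4,6,7,8,8a-octahydronaphthalen-1-yl]-3-methylbutyl]-2,4,6-trimethoxybenzene-1,3-dicarbaldehyde | CC(C)C[C@H](c1c(OC)c(C=O)c(OC)c(C=O)c1OC)[C@H]1CC[C@@H](C)C2=C[C@@H](C(C)(C)O)CC[C@@]21C | intermediate
28 | 5-[(1S)-1-[(1R,4R,6S,8aR)-6-(2-hydroxypropan-2-yl)-4,8a-dimethyl-1,2,3,4,6,7,8,8a-octahydronaphthalen-1-yl]-3-methylbutyl]-2,4,6-trihydroxybenzene-1,3-dicarbaldehyde | CC(C)C[C@H](c1c(O)c(C=O)c(O)c(C=O)c1O)[C@H]1CC[C@@H](C)C2=C[C@@H](C(C)(C)O)CC[C@@]21C | target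

**Step count and risks**

Total step count: 15. Longest linear sequence: 14 steps (steps 1–6 and 8–15; step 7 is the one-step side branch).

Steps most likely to fail:

Step 8. The acyl transfer may stall, or the sigmatropic shift at the congested tetrasubstituted C5=C10 alkene may be slow enough that elimination of the allylic ester or ketene formation competes. The fallback sets out from 14 and 12 and avoids enolate chemistry. Lactone 14 is O-ethylated with triethyloxonium tetrafluoroborate and treated with NaOEt to give the cyclic ortho ester (4S)-2,2-diethoxy-5,7-dimethoxy-4-(2-methylpropyl)-3,4-dihydro-2H-chromene F1. Heating 12 with F1 and catalytic 2,4,6-trimethylbenzoic acid in xylene at 140 °C should exchange one ethoxy group for the allylic alcohol, eliminate ethanol to a cyclic ketene acetal and rearrange (Johnson–Claisen) with the allyl unit entering anti to the isobutyl group. The route is rejoined at 18.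

Step 7. Conversion or facial selectivity may be poor because the C5 methoxy group crowds C4, and the magnesium enolate may fragment to a ketene and add a second Grignard equivalent. The fallback sets out from 13. Hayashi–Miyaura addition of (2-methylprop-1-en-1-yl)boronic acid with [Rh(acac)(C2H4)2] and SEGPHOS in dioxane/water should give (4R)-5,7-dimethoxy-4-(2-methylprop-1-en-1-yl)-3,4-dihydro-2H-chromen-2-one F2 (same spatial arrangement as 14). Hydrogenation of the side-chain alkene over palladium on carbon then rejoins the route at 14.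

Step 12. Hydrogen delivery to C4 may show poor facial selectivity, giving the C4 epimer, or the conjugated diene may be over-reduced. The fallback sets out from 23 and uses a bulkier reagent for the facial choice. Hydroboration with 9-BBN should add from the face opposite C14, and NaOH/H2O2 oxidation then gives 2-[(2S,4aR,5R,8R)-8-(hydroxymethyl)-4a-methyl-5-[(1S)-3-methyl-1-(2,4,6-trimethoxyphenyl)butyl]-2,3,4,4a,5,6,7,8-octahydronaphthalen-2-yl]propan-2-ol F3. Selective tosylation of the primary hydroxyl (TsCl, pyridine) gives the 8-(tosyloxymethyl) derivative F4, and displacement with LiBEt3H turns C15 into the methyl group. The route is rejoined at 24.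

Further compounds
F1 | step 8 | (4S)-2,2-diethoxy-5,7-dimethoxy-4-(2-methylpropyl)-3,4-dihydro-2H-chromene | CC(C)C[C@H]1CC(OCC)(OCC)Oc2cc(OC)cc(OC)c12
F2 | step 7 | (4R)-5,7-dimethoxy-4-(2-methylprop-1-en-1-yl)-3,4-dihydro-2H-chromen-2-one | CC(C)=C[C@H]1CC(=O)Oc2cc(OC)cc(OC)c12
F3 | step 12 | 2-[(2S,4aR,5R,8R)-8-(hydroxymethyl)-4a-methyl-5-[(1S)-3-methyl-1-(2,4,6-trimethoxyphenyl)butyl]-2,3,4,4a,5,6,7,8-octahydronaphthalen-2-yl]propan-2-ol | CC(C)C[C@H](c1c(OC)cc(OC)cc1OC)[C@H]1CC[C@@H](CO)C2=C[C@@H](C(C)(C)O)CC[C@@]21C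
F4 | step 12 | [(1R,4R,6S,8aR)-6-(2-hydroxypropan-2-yl)-8a-methyl-1-[(1S)-3-methyl-1-(2,4,6-trimethoxyphenyl)butyl]-1,2,3,4,6,7,8,8a-octahydronaphthalen-4-yl]methyl 4-methylbenzenesulfonate | CC(C)C[C@H](c1c(OC)cc(OC)cc1OC)[C@H]1CC[C@@H](COS(=O)(=O)c3ccc(C)cc3)C2=C[C@@H](C(C)(C)O)CC[C@@]21C
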